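## Analysis of the target

- The target is a germacranolide: a ten-membered carbocycle (C1–C10) trans-fused across C7–C8 to an α-methylene-γ-butyrolactone (C11, C12, C13, ring oxygen on C8). It carries a methyl group (C14) on C10, an acyloxymethyl group (C15) on C4 and a free hydroxyl on C6.
- The three stereocentres are contiguous: C6 (R), C7 (S) and C8 (S). O6, C11 and O8 lie on alternating faces (H6/H7 trans, H7/H8 trans), so on a six-membered ring all three substituents would be equatorial.
- Both ring olefins are trisubstituted and trans within the ring. C1=C10 is E. C4=C5 also has C3 and C6 trans, although its CIP label is Z because C15 carries oxygen.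
- Sensitive groups:
  - the exo-methylene lactone, a Michael acceptor;
  - the O15 ester, whose acyl part, (E)-2-(acetoxymethyl)but-2-enoate, is itself an acrylate with an allylic acetate;
  - the C6 hydroxyl, which is γ to the lactone carbonyl and can translactonise;
  - the 1,5-diene, which cyclises transannularly under acid and undergoes Cope rearrangement on heating.
- The difficulty is a strained medium ring with two geometrically defined trisubstituted olefins, a stereotriad, and three oxygens that must end up different (O6 free, O8 in the lactone, O15 acylated).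
- The strategy rests on one feature: C10=C1–C2–C3–C4=C5 is a 1,5-diene. Its Cope partner is the cyclohexane C5–C6–C7–C8–C9–C10 with a vinyl group on C10 and a 2-propenyl group on C5, in which C6, C7 and C8 are ring carbons with all substituents equatorial.

## Retrosynthetic reasoning

**Ester and silyl ether (40 ⇐ 39 ⇐ 32 + 38).** The O15–acyl bond is cut first, because the side-chain acid 38 tolerates neither strong base nor nucleophiles. The O6 silyl ether is removed last, so that O6 and O15 never compete for the acyl group and the free γ-hydroxy lactone appears only at the end.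

**Exocyclic methylene (32 ⇐ 31 ⇐ 29 ⇐ 28).** The C11=C13 bond is cut back to the saturated lactone 28 by a Mannich methylenation. The Michael acceptor is thus introduced only after all organometallic steps.

**C14 methyl (28 ⇐ 27).** The C10–C14 bond is cut to an enol triflate. The cross-coupling proceeds with retention, so the C1=C10 geometry is decided earlier, when the enolate is formed.

**Lactone carbonyl (27 ⇐ 26 ⇐ 25).** C12 is traced back to a lactol methyl ether, which survives Grignard reagents and potassium alkoxides. It is unmasked while C1=C10 is still an electron-poor enol triflate, before the acid-sensitive 1,5-diene exists.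

**Ten-membered ring (25 ⇐ 22).** C5–C10 is reconnected and C2–C3 is cut. This turns the ring into the trans-1-vinyl-2-alkenylcyclohexanol 22. The forward reaction is an anionic oxy-Cope ring expansion with enolate capture. It must deliver both olefins trans in the ring and keep the enolate at C1. What is gained is that no medium ring has to be closed end to end and that the stereotriad sits on a rigid chair.

**Vinyl carbinol (22 ⇐ 20 + 21).** The C10–vinyl bond is cut to ketone 20. Addition from the equatorial side gives the trans relation of the two alkenyl groups.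

**Cyclohexane ring (20 ⇐ 19 ⇐ 18 ⇐ 17 ⇐ 16).** After functional-group adjustment, the C5–C10 bond of the six-membered ring is cut to the open-chain aldehyde 16 (carbonyl-ene closure).

- Opening an epoxide on the preformed trans-fused bicycle, or adding to an enone there, is not used. Trans-diaxial opening and axial attack both work against the required all-equatorial pattern on a locked chair.
- In the ene closure the ring forms through a chair in which every substituent can take an equatorial position. The C15 oxygen is already in place.

**C5–C6 bond (16 ⇐ 15 ⇐ 14 ⇐ 13 ⇐ 8 + 12).** The allylic carbinol is cut to aldehyde 8 and the Z alkenyl iodide 12. The coupling must set C6 by Felkin–Anh control and keep the olefin geometry, which later decides which allylic hydrogen moves in the ene step.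

**C7–C8 bond and lactone (8 ⇐ 7 ⇐ 6 ⇐ 3 + 4; 3 ⇐ 1 + 2).** The trans-disubstituted lactone comes from a syn aldol between succinate imide 3 and aldehyde 4. The aldol sets C7 and C8 absolutely. Lactonisation onto O8 occurs before O6 exists, so the two oxygens are differentiated from the start.

**Side fragments (12 ⇐ 11 ⇐ 9; 38 ⇐ 37 ⇐ 36 ⇐ 35 ⇐ 33 + 34).** The Z iodide comes from carbometalation of propargyl alcohol 9. The acid 38 comes from a Baylis–Hillman adduct by acetate transposition.

## Alternatives that were turned down

**Alternative 1: silicon-tethered metathesis at C4=C5.**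

- Disconnection: the C4=C5 olefin. O6 and O15 are tied by a diisopropylsilylene group in the thirteen-membered diether A1.
- Forward key step: second-generation Grubbs catalyst, RuCl2(=CHPh)(PCy3)(H2IMes), joins the C4 methylene to the vinyl carbon on C6 with loss of ethylene. This gives the bridged lactone A2, with the ten-membered carbocycle and a seven-membered dioxasilepine.
- For it: the seven-membered ring can only hold a cis olefin, which is exactly the C15/C6-cis (ring-trans) geometry. A ring constraint enforces this geometry, which is stronger than the transition-state preference the chosen route relies on for this olefin. The conditions are neutral, so the lactone need not be masked.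
- Against it:
  - C1=C10 must already be present with E geometry, made by separate open-chain olefination.
  - A1 itself requires a thirteen-membered ring to be formed by double silylation.
  - The metathesis must forge a trisubstituted olefin in a strained cyclodecadiene from a 1,1-disubstituted olefin and an allylically oxygenated vinyl group. Both are slow partners, and dimerisation competes.
  - A2 lacks C13, and desilylation frees O6 and O15 together.
- Comparison: the chosen route sets both olefins in one event from ring stereochemistry. It expands a ring instead of closing one, and it arrives with O6 and O15 already distinguished as in 25.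

**Alternative 2: butenolide allylchromium closing C6–C7.**

- Disconnection: C6–C7. The open precursor A3 carries a bromomethyl butenolide and the C6 enal.
- Forward key step: CrCl2 (divalent chromium) turns the C13 bromide into an allylchromium that adds through C7 to the aldehyde. This closes the ring, creates C6 and C7 and unveils the exocyclic methylene, giving the hydroxy lactone A4.
- For it: it is the most convergent plan. The lactone is never masked, and after ring closure only desilylation and acylation remain. The chosen route needs eight steps after its key step, so Alternative 2 is clearly stronger on that point.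
- Against it:
  - The ten-membered ring, with two preformed trans trisubstituted olefins, is closed end to end against strain and entropy.
  - C6 and C7 must both be set relative to the single centre C8 through a flexible medium-ring transition state.
  - C8 of a butenolide is a base-labile γ position.
  - Both olefins of A3 must be built by acyclic chemistry.
- Comparison: the chosen strategy offers a stereotriad assembled on small rigid rings (6, 13, 17) and a ring-forming step driven by enolate formation. It pays for this with protecting-group steps.

**Alternative 3: B-alkyl Suzuki–Miyaura macrocyclisation at C1–C2.**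

- Disconnection: the sp2–sp3 bond C1–C2. The precursor A5 has an E vinyl iodide at C1 and a terminal vinyl group on C4.
- Forward key step: 9-BBN places boron on C2. PdCl2(dppf), reduced in the flask to zerovalent palladium, with Cs2CO3 then couples it to the iodide and gives the bis-silyl lactone A6.
- For it: the C1=C10 geometry is fixed in the iodide and retained, which is stronger than relying on a chair transition state. The lactone is tolerated, and the stereotriad can be set early on a simple lactone, as in the chosen route.
- Against it:
  - It is again an end-to-end closure of the strained ring.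
  - The vinyl group to be hydroborated is the terminus of a conjugated diene with C4=C5, so chemo- and regioselectivity of hydroboration are in doubt.
  - The C4=C5 geometry must be made separately.
  - A6 lacks C13 and has O6 and O15 identically protected.
- Comparison: the chosen route obtains both geometries and the ring in one step from 22 and needs no high dilution.

Key step: step 16

Remarks: germacrane numbering (C1–C15, O6, O8, O15) is used for all atoms in every intermediate. C12 of the lactol ether (19–26) is carried as an anomeric mixture, and the C10 carbinol of 17–19 is drawn as the expected equatorial epimer; neither centre survives. Compounds 1, 2, 4, 9, 21, 33 and 34 are taken to be commercial.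

## Route

Step 1
Reactants: 1 (R)-4-benzyl-1,3-oxazolidin-2-one; 2 methyl 4-chloro-4-oxobutanoate
Product: 3 (R)-4-benzyl-3-(4-methoxy-4-oxobutanoyl)-1,3-oxazolidin-2-one
Conditions: n-BuLi, THF, −78 °C; then 2, −78 to 0 °C
Reagents that add atoms: none
Why: N-acylation of the lithiated oxazolidinone by an acid chloride is the standard entry to these imides; the ester end of 2 is far less electrophilic than the acid chloride.

Step 2
Reactants: 3 (R)-4-benzyl-3-(4-methoxy-4-oxobutanoyl)-1,3-oxazolidin-2-one; 4 3-[(tert-butyldimethylsilyl)oxy]propanal
Product: 6 trans lactone imide (4R)-4-benzyl-3-{[(2S,3R)-2-{2-[(tert-butyldimethylsilyl)oxy]ethyl}-5-oxooxolan-3-yl]carbonyl}-1,3-oxazolidin-2-one, via syn aldol adduct 5 (not isolated)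
Conditions: Bu2BOTf, i-Pr2NEt, CH2Cl2, −78 to 0 °C; pH 7 buffer, MeOH, H2O2, 0 °C; then pyridinium p-toluenesulfonate (cat.), PhMe, 60 °C
Reagents that add atoms: none
Why: Evans syn aldol reaction: the Z boron enolate forms at the carbon alpha to the imide and adds to 4 through a closed chair whose face is fixed by the benzyl group of the (R) auxiliary, setting C7 and C8 (3R,4S in 5) in the 7,8-syn relation. The gamma-hydroxy ester then closes onto O8, which places the C6 acyl group and the C9 chain trans on the five-membered ring and ties up O8 before O6 exists.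

Step 3
Reactants: 6 trans lactone imide
Product: 7 S-ethyl (2S,3R)-2-{2-[(tert-butyldimethylsilyl)oxy]ethyl}-5-oxooxolane-3-carbothioate
Conditions: EtSH, n-BuLi, THF, −78 to 0 °C
Reagents that add atoms: ethanethiol, CCS
Why: Thiolate attacks the exocyclic imide carbonyl, the most electrophilic acyl group present, and releases the auxiliary; the lactone is untouched and the trans ring substitution is the thermodynamic one.

Step 4
Reactants: 7 S-ethyl thioester
Product: 8 (2S,3R)-2-{2-[(tert-butyldimethylsilyl)oxy]ethyl}-5-oxooxolane-3-carbaldehyde
Conditions: Et3SiH, Pd on carbon (cat.), acetone, rt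
Reagents that add atoms: none
Why: Fukuyama reduction: zerovalent palladium inserts into the C–S bond and the silane delivers hydride, giving the C6 aldehyde under neutral conditions that spare the lactone and do not epimerise or eliminate the beta-acyloxy aldehyde.

Step 5
Reactants: 9 prop-2-yn-1-ol
Product: 11 (Z)-3-iodo-2-methylprop-2-en-1-ol, via alkenylmagnesium alkoxide 10 (not isolated)
Conditions: MeMgBr (2.5 equiv), CuI (10 mol %), Et2O, −10 °C to rt; then I2, −78 to 0 °C
Reagents that add atoms: methylmagnesium bromide, C[Mg]Br; iodine, II
Why: Copper-catalysed anti carbomagnesiation of the propargylic alkoxide puts methyl on the inner carbon and magnesium on the terminal carbon within a five-membered chelate, cis to the CH2O group; iodinolysis retains this geometry.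

Step 6
Reactants: 11 (Z)-3-iodo-2-methylprop-2-en-1-ol
Product: 12 1-({[(2Z)-3-iodo-2-methylprop-2-en-1-yl]oxy}methyl)-4-methoxybenzene
Conditions: NaH, 4-methoxybenzyl chloride, n-Bu4NI (cat.), THF/DMF, 0 °C to rt
Reagents that add atoms: 4-methoxybenzyl chloride, COc1ccc(CCl)cc1
Why: Williamson etherification of the primary allylic alkoxide; the vinylic iodide is inert under these conditions.

Step 7
Reactants: 8 lactone aldehyde; 12 Z alkenyl iodide
Product: 13 (4S,5S)-5-{2-[(tert-butyldimethylsilyl)oxy]ethyl}-4-{(1R,2Z)-1-hydroxy-4-[(4-methoxybenzyl)oxy]-3-methylbut-2-en-1-yl}oxolan-2-one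
Conditions: CrCl2 (4 equiv), NiCl2 (1 mol %), DMSO, rt
Reagents that add atoms: none
Why: Nozaki–Hiyama–Kishi coupling: the alkenylchromium species (trivalent chromium) keeps the Z geometry and adds only to the aldehyde, not to the lactone. Felkin–Anh attack anti to the C7–C8 bond, the more substituted and oxygen-bearing branch, should favour the 6R carbinol, with O6 syn to C11 along the C5–C8 chain.

Step 8
Reactants: 13 allylic alcohol
Product: 14 C6 tert-butyldimethylsilyl ether of 13 (bis-silyl ether)
Conditions: TBSOTf, 2,6-lutidine, CH2Cl2, −78 °C
Reagents that add atoms: tert-butyldimethylsilyl trifluoromethanesulfonate, CC(C)(C)[Si](C)(C)OS(=O)(=O)C(F)(F)F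
Why: The silyl triflate silylates the hindered secondary allylic alcohol quickly at low temperature and so removes the free gamma-hydroxyl before it can translactonise onto C12.

Step 9
Reactants: 14 bis-silyl ether
Product: 15 primary alcohol (C10 hydroxyl free, C6 silyl ether kept)
Conditions: HF·pyridine, pyridine, THF, 0 °C
Reagents that add atoms: none
Why: Fluoride-mediated desilylation is much faster at the unhindered primary silyl ether than at the secondary allylic one flanked by C5 and C7; the pyridine buffer protects the lactone and the PMB ether.

Step 10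
Reactants: 15 primary alcohol
Product: 16 [(2S,3R)-3-{(1R,2Z)-1-[(tert-butyldimethylsilyl)oxy]-4-[(4-methoxybenzyl)oxy]-3-methylbut-2-en-1-yl}-5-oxooxolan-2-yl]acetaldehyde
Conditions: Dess–Martin periodinane, NaHCO3, CH2Cl2, 0 °C to rt
Reagents that add atoms: none
Why: Dess–Martin oxidation of the primary alcohol under buffered, non-basic conditions gives the C10 aldehyde without beta-elimination of the lactone oxygen on C8; the aldehyde is used at once.

Step 11
Reactants: 16 lactone aldehyde
Product: 17 trans-fused 4-[(tert-butyldimethylsilyl)oxy]-6-hydroxy-5-{3-[(4-methoxybenzyl)oxy]prop-1-en-2-yl}hexahydro-1-benzofuran-2(3H)-one (benzofuran C4, C5, C6 = germacrane C6, C5, C10; all substituents equatorial)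
Conditions: Me2AlCl (2 equiv), CH2Cl2, −78 to −20 °C
Reagents that add atoms: none
Why: Lewis-acid-promoted intramolecular carbonyl-ene reaction of the citronellal-to-isopulegol kind: the complexed aldehyde C10 bonds to C5 while hydrogen passes to oxygen from the methyl group cis to H5, creating the C4=C3 methylene and leaving CH2OPMB on C4. The closing chair is fixed by the trans-fused lactone and the equatorial C6 silyloxy group, and 1,3-allylic strain with the cis CH2OPMB group forces the new C5 substituent equatorial, trans to O6; the configuration of the C10 carbinol is immaterial.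

Step 12
Reactants: 17 hydroxy lactone
Product: 18 lactol (C12 hemiacetal; octahydro-1-benzofuran-2,6-diol)
Conditions: i-Bu2AlH (2.2 equiv), CH2Cl2, −78 °C
Reagents that add atoms: none
Why: Reduction of the gamma-lactone by the aluminium hydride stops at the lactol because the tetrahedral aluminate is stable at −78 °C; the free C10 hydroxyl only consumes one equivalent of hydride.

Step 13
Reactants: 18 lactol
Product: 19 lactol methyl ether (2-methoxy-octahydro-1-benzofuran-6-ol, anomeric mixture)
Conditions: MeOH, pyridinium p-toluenesulfonate (cat.), rt
Reagents that add atoms: methanol, CO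
Why: Acid-catalysed acetalisation of the lactol through its oxocarbenium ion; the lactone carbonyl is thereby masked against the Grignard reagent and the strong base of the following steps.

Step 14
Reactants: 19 lactol methyl ether
Product: 20 ketone (C10 carbonyl; 4-[(tert-butyldimethylsilyl)oxy]-2-methoxy-5-{3-[(4-methoxybenzyl)oxy]prop-1-en-2-yl}hexahydro-1-benzofuran-6(2H)-one)
Conditions: Dess–Martin periodinane, NaHCO3, CH2Cl2, 0 °C
Reagents that add atoms: none
Why: Buffered Dess–Martin oxidation of the secondary alcohol; neutral conditions avoid migration of the beta,gamma olefin into conjugation and loss of the beta-silyloxy group, and the equatorial C5 alkenyl group is already the thermodynamic arrangement.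

Step 15
Reactants: 20 ketone; 21 vinylmagnesium bromide
Product: 22 trans-1-vinyl-2-alkenylcyclohexanol fused to the lactol methyl ether (vinyl on C10 equatorial, hydroxyl axial)
Conditions: CeCl3 (anhydrous), THF; 21, −78 °C
Reagents that add atoms: none
Why: The vinylcerium reagent is nucleophilic but weakly basic, so the doubly activated C5–H is not removed. Attack from the equatorial side of the locked chair, the axial path being shielded by the axial hydrogens on C6 and C8, should place the vinyl group equatorial and trans to the C5 alkenyl group.

Step 16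
Reactants: 22 trans-1-vinyl-2-alkenylcyclohexanol
Product: 25 E,E-cyclodecadienyl C10 enol triflate, via potassium alkoxide 23 (not isolated), via potassium enolate 24 (not isolated)
Conditions: KH, 18-crown-6, THF, 0 °C to rt; then PhNTf2, −78 °C
Reagents that add atoms: N-phenylbis(trifluoromethanesulfonimide), O=S(=O)(N(c1ccccc1)S(=O)(=O)C(F)(F)F)C(F)(F)F; potassium hydride, [K+].[H-] (potassium of 23 and 24 only)
Why: Anionic oxy-Cope rearrangement with enolate capture, the known route from trans-1,2-dialkenylcyclohexanols to E-cyclodec-5-enone enol derivatives. KH gives alkoxide 23, which the crown ether frees from its cation; its [3,3] shift joins C2 to C3 and breaks C5–C10, so the cyclohexane opens into the ten-membered ring. The ring is therefore closed by ring expansion through a six-centre chair, not by end-to-end cyclisation, and needs no high dilution. No stereocentre is created, and C6, C7 and C8 are untouched. Both olefin geometries follow from the chair, in which the ring bonds C5–C6 and C9–C10 are equatorial because the two alkenyl groups are trans-diequatorial on a chair locked by the trans-fused acetal ring: C6 ends up trans to C3 across C4=C5 and C9 trans to C2 across the C10=C1 enolate. The step needs the enolate to stay at C1, since a C9 enolate would expel O8; 24 forms irreversibly under aprotic conditions and is O-sulfonylated at −78 °C before proton transfer can occur. Enolate formation supplies the driving force that the neutral elemane-to-germacrane direction lacks.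

Step 17
Reactants: 25 enol triflate lactol methyl ether
Product: 26 enol triflate lactol (C12 hemiacetal)
Conditions: AcOH/THF/H2O (3:1:1), rt
Reagents that add atoms: water, O
Why: Mild aqueous acid hydrolyses the 2-methoxytetrahydrofuran acetal through its oxocarbenium ion. It is done while C1=C10 is still an electron-poor enol triflate, so the acid-promoted transannular cyclisation typical of germacra-1(10),4-dienes has no nucleophilic olefin partner; the secondary silyl ether and the PMB ether survive.

Step 18
Reactants: 26 enol triflate lactol
Product: 27 enol triflate lactone (8,12-olide)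
Conditions: n-Pr4N[RuO4] (5 mol %), N-methylmorpholine N-oxide, 4 Å molecular sieves, CH2Cl2, rt
Reagents that add atoms: none
Why: Ley–Griffith oxidation (perruthenate, heptavalent ruthenium) converts the lactol into the gamma-lactone under neutral conditions; nothing else in 26 is oxidised.

Step 19
Reactants: 27 enol triflate lactone
Product: 28 6-O-TBS 15-O-PMB germacra-1(10),4-dien-8,12-olide (C14 methyl on C10, no C13)
Conditions: MeZnCl, Pd(PPh3)4 (5 mol %), THF, rt to 40 °C
Reagents that add atoms: methylzinc chloride, C[Zn]Cl
Why: Negishi coupling: oxidative addition of zerovalent palladium to the enol triflate, transmetalation from zinc and reductive elimination replace the triflate by methyl with retention, so the geometry set in step 16 is kept; organozinc reagents tolerate the lactone.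

Step 20
Reactants: 28 diene lactone
Product: 29 11-(dimethylaminomethyl) lactone (Mannich base, C11 epimers)
Conditions: LiN(i-Pr)2, THF, −78 °C; then CH2=NMe2+ I− (Eschenmoser's salt), −78 °C to rt
Reagents that add atoms: N,N-dimethylmethyleneiminium iodide, C=[N+](C)C.[I-]
Why: Mannich reaction of the lactone lithium enolate, C11 being the only enolisable position, with the preformed iminium salt; the new C11 centre is destroyed in the next step.

Step 21
Reactants: 29 Mannich base
Product: 31 6-O-TBS 15-O-PMB α-methylene lactone, via ammonium iodide 30 (not isolated)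
Conditions: MeI, MeOH, rt; then NaHCO3 (aq), CH2Cl2, rt
Reagents that add atoms: iodomethane, CI (its atoms appear in 30 only)
Why: Quaternisation of the amine followed by E1cB elimination under mild base gives the exocyclic C11=C13 olefin, the standard finish for α-methylene lactones.

Step 22
Reactants: 31 PMB ether
Product: 32 6-O-TBS 15-hydroxy germacra-1(10),4,11(13)-trien-8,12-olide
Conditions: DDQ, CH2Cl2/pH 7 buffer (10:1), 0 °C
Reagents that add atoms: none
Why: Oxidative cleavage of the PMB ether through its benzylic cation, which water hydrolyses; the silyl ether, the lactone and the non-conjugated olefins do not react in buffered medium at 0 °C.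

Step 23
Reactants: 33 tert-butyl prop-2-enoate; 34 acetaldehyde
Product: 35 tert-butyl 3-hydroxy-2-methylidenebutanoate (racemic)
Conditions: DABCO, 1,4-dioxane/H2O, rt
Reagents that add atoms: none
Why: Morita–Baylis–Hillman reaction: the amine adds to the acrylate, the enolate adds to acetaldehyde and the amine is expelled.

Step 24
Reactants: 35 tert-butyl 3-hydroxy-2-methylidenebutanoate
Product: 36 tert-butyl 3-acetoxy-2-methylidenebutanoate
Conditions: Ac2O, Et3N, DMAP (cat.), CH2Cl2, 0 °C
Reagents that add atoms: acetic anhydride, CC(=O)OC(C)=O
Why: Acetylation of the secondary allylic alcohol under nucleophilic catalysis.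

Step 25
Reactants: 36 tert-butyl 3-acetoxy-2-methylidenebutanoate
Product: 37 tert-butyl (E)-2-(acetoxymethyl)but-2-enoate
Conditions: DABCO (20 mol %), THF, reflux
Reagents that add atoms: none
Why: Amine-catalysed 1,3-transposition of a Baylis–Hillman acetate (SN2′ addition of the amine, return of acetate at the primary carbon) gives the conjugated trisubstituted olefin under thermodynamic control; the E isomer, with the methyl group trans to the ester, is the more stable one.

Step 26
Reactants: 37 tert-butyl (E)-2-(acetoxymethyl)but-2-enoate
Product: 38 (E)-2-(acetoxymethyl)but-2-enoic acid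
Conditions: CF3CO2H, CH2Cl2, 0 °C to rt
Reagents that add atoms: none
Why: Acidolysis of the tert-butyl ester through the tert-butyl cation frees the acid; the acetate and the olefin geometry are unaffected.

Step 27
Reactants: 32 C15 alcohol; 38 (E)-2-(acetoxymethyl)but-2-enoic acid
Product: 39 6-O-TBS ether of the target
Conditions: N,N'-dicyclohexylcarbodiimide, DMAP (10 mol %), CH2Cl2, 0 °C
Reagents that add atoms: none
Why: Steglich esterification of the unhindered primary allylic alcohol; low temperature and little DMAP limit SN2′ attack of the catalyst on the allylic acetate of the acyl donor and conjugate addition to the methylene lactone.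

Step 28
Reactants: 39 6-O-TBS ether of the target
Product: 40 target, (6R,7S,8S)-6-hydroxy-15-[(E)-2-(acetoxymethyl)but-2-enoyloxy]germacra-1(10),4,11(13)-trien-8,12-olide
Conditions: HF·pyridine, pyridine, THF, 0 °C to rt
Reagents that add atoms: none
Why: Fluoride cleaves the secondary silyl ether under buffered, non-basic conditions that leave both esters, the methylene lactone and the 1,5-diene intact; base is avoided because the freed C6 hydroxyl could translactonise onto C12.

## Compound list

1 | (R)-4-benzyl-1,3-oxazolidin-2-one | O=C1N[C@H](Cc2ccccc2)CO1 | starting material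
2 | methyl 4-chloro-4-oxobutanoate | COC(=O)CCC(Cl)=O | starting material
3 | (R)-4-benzyl-3-(4-methoxy-4-oxobutanoyl)-1,3-oxazolidin-2-one | COC(=O)CCC(=O)N1[C@H](Cc2ccccc2)COC1=O | intermediate
4 | 3-[(tert-butyldimethylsilyl)oxy]propanal | O=CCCO[Si](C)(C)C(C)(C)C | starting material
5 | methyl (3R,4S)-3-{[(4R)-4-benzyl-2-oxo-1,3-oxazolidin-3-yl]carbonyl}-6-[(tert-butyldimethylsilyl)oxy]-4-hydroxyhexanoate (syn aldol adduct) | COC(=O)C[C@@H](C(=O)N1[C@H](Cc2ccccc2)COC1=O)[C@@H](O)CCO[Si](C)(C)C(C)(C)C | intermediate (not isolated)
6 | (4R)-4-benzyl-3-{[(2S,3R)-2-{2-[(tert-butyldimethylsilyl)oxy]ethyl}-5-oxooxolan-3-yl]carbonyl}-1,3-oxazolidin-2-one (trans lactone imide) | O=C1C[C@@H](C(=O)N2[C@H](Cc3ccccc3)COC2=O)[C@H](CCO[Si](C)(C)C(C)(C)C)O1 | intermediate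
7 | S-ethyl (2S,3R)-2-{2-[(tert-butyldimethylsilyl)oxy]ethyl}-5-oxooxolane-3-carbothioate | O=C1C[C@@H](C(=O)SCC)[C@H](CCO[Si](C)(C)C(C)(C)C)O1 | intermediate
8 | (2S,3R)-2-{2-[(tert-butyldimethylsilyl)oxy]ethyl}-5-oxooxolane-3-carbaldehyde | O=C1C[C@@H](C=O)[C@H](CCO[Si](C)(C)C(C)(C)C)O1 | intermediate
9 | prop-2-yn-1-ol | C#CCO | starting material
10 | bromomagnesium (Z)-3-(bromomagnesio)-2-methylprop-2-en-1-olate | C/C(CO[Mg]Br)=C/[Mg]Br | intermediate (not isolated)
11 | (Z)-3-iodo-2-methylprop-2-en-1-ol | C/C(CO)=C/I | intermediate
12 | 1-({[(2Z)-3-iodo-2-methylprop-2-en-1-yl]oxy}methyl)-4-methoxybenzene | C/C(COCc1ccc(OC)cc1)=C/I | intermediate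
13 | (4S,5S)-5-{2-[(tert-butyldimethylsilyl)oxy]ethyl}-4-{(1R,2Z)-1-hydroxy-4-[(4-methoxybenzyl)oxy]-3-methylbut-2-en-1-yl}oxolan-2-one | O=C1C[C@@H]([C@H](O)/C=C(/C)COCc2ccc(OC)cc2)[C@H](CCO[Si](C)(C)C(C)(C)C)O1 | intermediate
14 | C6 tert-butyldimethylsilyl ether of 13 (trans lactone, 6R, Z olefin) | O=C1C[C@@H]([C@H](O[Si](C)(C)C(C)(C)C)/C=C(/C)COCc2ccc(OC)cc2)[C@H](CCO[Si](C)(C)C(C)(C)C)O1 | intermediate
15 | trans lactone with 2-hydroxyethyl group on C8 and C6 silyl ether | O=C1C[C@@H]([C@H](O[Si](C)(C)C(C)(C)C)/C=C(/C)COCc2ccc(OC)cc2)[C@H](CCO)O1 | intermediate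
16 | [(2S,3R)-3-{(1R,2Z)-1-[(tert-butyldimethylsilyl)oxy]-4-[(4-methoxybenzyl)oxy]-3-methylbut-2-en-1-yl}-5-oxooxolan-2-yl]acetaldehyde | O=C1C[C@@H]([C@H](O[Si](C)(C)C(C)(C)C)/C=C(/C)COCc2ccc(OC)cc2)[C@H](CC=O)O1 | intermediate
17 | trans-fused 4-[(tert-butyldimethylsilyl)oxy]-6-hydroxy-5-{3-[(4-methoxybenzyl)oxy]prop-1-en-2-yl}hexahydro-1-benzofuran-2(3H)-one, all ring substituents equatorial | O[C@H]1[C@H](C(=C)COCc2ccc(OC)cc2)[C@@H](O[Si](C)(C)C(C)(C)C)[C@@H]3CC(=O)O[C@H]3C1 | intermediate
18 | corresponding lactol, octahydro-1-benzofuran-2,6-diol | O[C@H]1[C@H](C(=C)COCc2ccc(OC)cc2)[C@@H](O[Si](C)(C)C(C)(C)C)[C@@H]3CC(O)O[C@H]3C1 | intermediate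
19 | corresponding 2-methoxy acetal, 2-methoxy-octahydro-1-benzofuran-6-ol | O[C@H]1[C@H](C(=C)COCc2ccc(OC)cc2)[C@@H](O[Si](C)(C)C(C)(C)C)[C@@H]3CC(OC)O[C@H]3C1 | intermediate
20 | 4-[(tert-butyldimethylsilyl)oxy]-2-methoxy-5-{3-[(4-methoxybenzyl)oxy]prop-1-en-2-yl}hexahydro-1-benzofuran-6(2H)-one | O=C1[C@H](C(=C)COCc2ccc(OC)cc2)[C@@H](O[Si](C)(C)C(C)(C)C)[C@@H]3CC(OC)O[C@H]3C1 | intermediate
21 | vinylmagnesium bromide | C=C[Mg]Br | starting material
22 | trans-1-vinyl-2-alkenylcyclohexanol fused to the lactol methyl ether (6-ethenyl-octahydro-1-benzofuran-6-ol; vinyl equatorial, hydroxyl axial) | C=C[C@@]1(O)[C@H](C(=C)COCc2ccc(OC)cc2)[C@@H](O[Si](C)(C)C(C)(C)C)[C@@H]3CC(OC)O[C@H]3C1 | intermediate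
23 | potassium alkoxide of 22 | C=C[C@@]1([O-])[C@H](C(=C)COCc2ccc(OC)cc2)[C@@H](O[Si](C)(C)C(C)(C)C)[C@@H]3CC(OC)O[C@H]3C1.[K+] | intermediate (not isolated)
24 | potassium C10 enolate of the E-cyclodec-4-enone (enolate olefin C10=C1) | [K+].[O-]\C1=C/CC/C(COCc2ccc(OC)cc2)=C/[C@@H](O[Si](C)(C)C(C)(C)C)[C@@H]3CC(OC)O[C@H]3C1 | intermediate (not isolated)
25 | E,E-cyclodecadienyl C10 enol triflate, lactol methyl ether | FC(F)(F)S(=O)(=O)O\C1=C/CC/C(COCc2ccc(OC)cc2)=C/[C@@H](O[Si](C)(C)C(C)(C)C)[C@@H]3CC(OC)O[C@H]3C1 | intermediate
26 | C10 enol triflate, lactol | FC(F)(F)S(=O)(=O)O\C1=C/CC/C(COCc2ccc(OC)cc2)=C/[C@@H](O[Si](C)(C)C(C)(C)C)[C@@H]3CC(O)O[C@H]3C1 | intermediate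
27 | C10 enol triflate, 8,12-lactone | FC(F)(F)S(=O)(=O)O\C1=C/CC/C(COCc2ccc(OC)cc2)=C/[C@@H](O[Si](C)(C)C(C)(C)C)[C@@H]3CC(=O)O[C@H]3C1 | intermediate
28 | 6-O-TBS 15-O-PMB germacra-1(10),4-dien-8,12-olide | C1C(=O)O[C@H]2C/C(C)=C/CC/C(COCc3ccc(OC)cc3)=C/[C@@H](O[Si](C)(C)C(C)(C)C)[C@H]12 | intermediate
29 | 11-(dimethylaminomethyl) derivative of 28 | CN(C)CC1C(=O)O[C@H]2C/C(C)=C/CC/C(COCc3ccc(OC)cc3)=C/[C@@H](O[Si](C)(C)C(C)(C)C)[C@H]12 | intermediate
30 | trimethylammonium iodide of 29 | C[N+](C)(C)CC1C(=O)O[C@H]2C/C(C)=C/CC/C(COCc3ccc(OC)cc3)=C/[C@@H](O[Si](C)(C)C(C)(C)C)[C@H]12.[I-] | intermediate (not isolated)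
31 | 6-O-TBS 15-O-PMB germacra-1(10),4,11(13)-trien-8,12-olide | C=C1C(=O)O[C@H]2C/C(C)=C/CC/C(COCc3ccc(OC)cc3)=C/[C@@H](O[Si](C)(C)C(C)(C)C)[C@H]12 | intermediate
32 | 6-O-TBS 15-hydroxy germacra-1(10),4,11(13)-trien-8,12-olide | C=C1C(=O)O[C@H]2C/C(C)=C/CC/C(CO)=C/[C@@H](O[Si](C)(C)C(C)(C)C)[C@H]12 | intermediate
33 | tert-butyl prop-2-enoate | C=CC(=O)OC(C)(C)C | starting material
34 | acetaldehyde | CC=O | starting material
35 | tert-butyl 3-hydroxy-2-methylidenebutanoate (racemic) | CC(O)C(=C)C(=O)OC(C)(C)C | intermediate
36 | tert-butyl 3-acetoxy-2-methylidenebutanoate (racemic) | CC(OC(C)=O)C(=C)C(=O)OC(C)(C)C | intermediate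
37 | tert-butyl (E)-2-(acetoxymethyl)but-2-enoate | CC(C)(C)OC(=O)/C(=C/C)COC(C)=O | intermediate
38 | (E)-2-(acetoxymethyl)but-2-enoic acid | OC(=O)/C(=C/C)COC(C)=O | intermediate
39 | 6-O-TBS ether of the target | C=C1C(=O)O[C@H]2C/C(C)=C/CC/C(COC(=O)/C(=C/C)COC(C)=O)=C/[C@@H](O[Si](C)(C)C(C)(C)C)[C@H]12 | intermediate
40 | CNP0184624.1, (6R,7S,8S)-6-hydroxy-15-[(E)-2-(acetoxymethyl)but-2-enoyloxy]germacra-1(10),4,11(13)-trien-8,12-olide | C=C1C(=O)O[C@H]2C/C(C)=C/CC/C(COC(=O)/C(=C/C)COC(C)=O)=C/[C@@H](O)[C@H]12 | target

## Step count and least certain steps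

Total step count: 28. Longest linear sequence: 22 steps (steps 1–4, 7–22, 27, 28). Steps 5–6 and 23–26 make the two side fragments.

**Step 16 (key step).**
- What may go wrong: proton transfer within or between enolate molecules before O-sulfonylation would move the enolate from C1 to C9 and trigger beta-elimination of O8, opening the acetal ring. A second risk is migration of the silyl group from O6 to the C10 alkoxide before the [3,3] shift, which would remove the alkoxide that drives the rearrangement.
- Fallback (from 22, returning at 25): trap in two stages. After the rearrangement with KH and 18-crown-6, chlorotrimethylsilane is added at −78 °C, since silylation is faster than triflation. This gives the C10 trimethylsilyl enol ether F1, which is regiochemically stable and can be isolated. Methyllithium in THF at 0 °C then regenerates the regiodefined lithium enolate without crown ether, and N-(5-chloropyridin-2-yl)bis(trifluoromethanesulfonimide) converts it into 25.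

**Step 11 (carbonyl-ene closure).**
- What may go wrong: the olefin carries two allylic C–O bonds and may be too poor a nucleophile. The Lewis acid could then ionise the allylic silyl ether or promote beta-elimination of the aldehyde faster than ring closure.
- Fallback (from 8 and 9, returning at 17): replace the ene reaction by an intramolecular Hosomi–Sakurai allylation. The olefin becomes a far better nucleophile, and silicon fixes where the new methylene appears.
  - Propargyl alcohol 9 with (trimethylsilyl)methylmagnesium chloride and CuI, then iodine, gives (E)-3-iodo-2-[(trimethylsilyl)methyl]prop-2-en-1-ol F2.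
  - PMB protection gives the iodide F3.
  - Nozaki–Hiyama–Kishi coupling with 8 gives the allylic alcohol F4.
  - Silylation gives the bis-silyl ether F5.
  - Selective primary desilylation gives the alcohol F6.
  - Dess–Martin oxidation gives the allylsilane aldehyde F7.
  - BF3·OEt2 in CH2Cl2 at −78 °C closes C5–C10 with loss of the silyl group and gives 17.

**Step 7 (C6 carbinol).**
- What may go wrong: poor facial selectivity at the aldehyde, because the two branches on C7 (C8 and C11) differ only moderately. Translactonisation of the free gamma-hydroxy lactone is also possible if silylation is delayed.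
- Fallback (from the epimer mixture of 13, returning at 13): oxidise with Dess–Martin periodinane to the Z enone F8, then reduce under reagent control with a Corey–Bakshi–Shibata oxazaborolidine and catecholborane at −78 °C. Both antipodes of the catalyst are available, so the matched one for the 6R carbinol would be selected.

**Step 15 (vinyl addition).**
- What may go wrong: deprotonation of the doubly activated C5–H by the organometallic reagent, followed by loss of the beta-silyloxy group or olefin migration. Attack from the axial side would give the cis dialkenyl isomer.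
- Fallback (from 20, returning at 22): build the vinyl carbinol in two one-carbon steps. Dimethylsulfoxonium methylide (Corey–Chaykovsky reaction under thermodynamic betaine control) should give the spiro-epoxide F9 with the new CH2 equatorial and the oxygen axial. An excess of dimethylsulfonium methylide then opens the epoxide at CH2 and eliminates dimethyl sulfide to give the vinyl carbinol 22.

## Further compounds

F1 | step 16 | C10 trimethylsilyl enol ether of the E,E-cyclodecadiene (lactol methyl ether) | C[Si](C)(C)O\C1=C/CC/C(COCc2ccc(OC)cc2)=C/[C@@H](O[Si](C)(C)C(C)(C)C)[C@@H]3CC(OC)O[C@H]3C1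
F2 | step 11 | (E)-3-iodo-2-[(trimethylsilyl)methyl]prop-2-en-1-ol | C[Si](C)(C)C/C(CO)=C/I
F3 | step 11 | (E)-1-iodo-3-[(4-methoxybenzyl)oxy]-2-[(trimethylsilyl)methyl]prop-1-ene | C[Si](C)(C)C/C(COCc1ccc(OC)cc1)=C/I
F4 | step 11 | allylsilane analogue of 13 (C6 alcohol) | O=C1C[C@@H]([C@H](O)/C=C(/C[Si](C)(C)C)COCc2ccc(OC)cc2)[C@H](CCO[Si](C)(C)C(C)(C)C)O1
F5 | step 11 | allylsilane analogue of 14 (bis-silyl ether) | O=C1C[C@@H]([C@H](O[Si](C)(C)C(C)(C)C)/C=C(/C[Si](C)(C)C)COCc2ccc(OC)cc2)[C@H](CCO[Si](C)(C)C(C)(C)C)O1
F6 | step 11 | allylsilane analogue of 15 (primary alcohol) | O=C1C[C@@H]([C@H](O[Si](C)(C)C(C)(C)C)/C=C(/C[Si](C)(C)C)COCc2ccc(OC)cc2)[C@H](CCO)O1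
F7 | step 11 | allylsilane analogue of 16 (aldehyde) | O=C1C[C@@H]([C@H](O[Si](C)(C)C(C)(C)C)/C=C(/C[Si](C)(C)C)COCc2ccc(OC)cc2)[C@H](CC=O)O1
F8 | step 7 | Z enone, C6 ketone of 13 | O=C1C[C@@H](C(=O)/C=C(/C)COCc2ccc(OC)cc2)[C@H](CCO[Si](C)(C)C(C)(C)C)O1
F9 | step 15 | C10 spiro-epoxide of 20 (CH2 equatorial, oxygen axial) | C1O[C@@]12[C@H](C(=C)COCc3ccc(OC)cc3)[C@@H](O[Si](C)(C)C(C)(C)C)[C@@H]4CC(OC)O[C@H]4C2
A1 | alternative 1 | thirteen-membered O6,O15-diisopropylsilylene diether with C4 methylene and C6 vinyl group | C1C(=O)O[C@H]2C/C(C)=C/CCC(=C)CO[Si](C(C)C)(C(C)C)O[C@H](C=C)[C@H]12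
A2 | alternative 1 | O6,O15-silylene-bridged germacradien-8,12-olide lacking the C13 methylene | C1C(=O)O[C@H]2C/C(C)=C/CC/C3=C/[C@@H](O[Si](C(C)C)(C(C)C)OC3)[C@H]12
A3 | alternative 2 | 13-bromo butenolide with C6 enal (6,7-seco precursor) | BrCC1=C[C@H](C/C(C)=C/CC/C(CO[Si](C)(C)C(C)(C)C)=C/C=O)OC1=O
A4 | alternative 2 | 15-O-silyl 6-hydroxy germacradien-8,12-olide | C=C1C(=O)O[C@H]2C/C(C)=C/CC/C(CO[Si](C)(C)C(C)(C)C)=C/[C@@H](O)[C@H]12
A5 | alternative 3 | 1,2-seco precursor with C1 vinyl iodide and terminal vinyl group on C4 | C1C(=O)O[C@@H](C/C(C)=C/I)[C@@H]1[C@H](O[Si](C)(C)C(C)(C)C)/C=C(/C=C)CO[Si](C)(C)C(C)(C)C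
A6 | alternative 3 | 6,15-bis-O-silyl germacradien-8,12-olide lacking the C13 methylene | C1C(=O)O[C@H]2C/C(C)=C/CC/C(CO[Si](C)(C)C(C)(C)C)=C/[C@@H](O[Si](C)(C)C(C)(C)C)[C@H]12
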